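The earlier runs and the new flask come from a simulation on assumed constants; the scatter is artificial.

We settle the three schedules by following one substrate molecule and asking its chances at the fork between target and everything else.

| flask | substrate | coupling partner | remark | time |
|---|---|---|---|---|
| maple | 0.98 M (in portions, 3) | 0.54 M | run made earlier; portions every 2.0 h |  |
| ash | 0.98 M (in portions, 3) | 2.2 M | run made earlier; portions every 2.0 h |  |
| alder | 2 M (in portions, 3) | 1.08 M | run made earlier; portions every 2.0 h |  |
| summer | 0.98 M (in portions, 3) | 1.08 M | the portions of substrate follow each other after 2.0 h, the first at the start | 50 h |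
| winter | 0.98 M (in portions, 3) | 1.08 M | the portions of substrate follow each other after 4.0 h, the first at the start | 50 h |
| autumn | 0.98 M (in portions, 3) | 1.08 M | the portions of substrate follow each other after 8.0 h, the first at the start | 50 h |

| run | time / h | target / % | substrate / % |
|---|---|---|---|
| maple | 5.00 | 3.2 | 74.6 |
| maple | 10.0 | 6.6 | 45.1 |
| maple | 15.0 | 8.6 | 30.4 |
| maple | 30.0 | 11.9 | 12.1 |
| maple | 60.0 | 12.8 | 4.7 |
| ash | 5.00 | 11.1 | 62.8 |
| ash | 10.0 | 20.2 | 29.6 |
| ash | 15.0 | 26.1 | 15.6 |
| ash | 30.0 | 32.1 | 5.3 |
| ash | 60.0 | 36.1 | 2.6 |
| alder | 5.00 | 4.8 | 62.8 |
| alder | 15.0 | 12.1 | 18.9 |
| alder | 30.0 | 15.7 | 5.8 |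
| alder | 40.0 | 15.5 | 3.9 |
| alder | 60.0 | 17.7 | 2.8 |

(standard deviation of a reading: 0.5 percentage points)

- the earlier runs were read with a standard deviation of 0.5 percentage points
- a reading or a percentage of target counts all its forms, free or not
- "hardly changes" means that all values lie within two and a half points (for a concentration: within two and a half percent of the largest)
- a reading of substrate is of its free form alone

- amount of target at the end, in percent of the substrate charged for summer, winter, autumn, in this order
- the course of these numbers from the first flask to the last (rises, then falls / falls all the way / hardly changes / falls, then rises / rises all the way)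

Count the target against the substrate gone elsewhere, that is, neither free nor target, and divide these odds by the starting coupling partner. At 60.0 h, the maple run reads 0.287 L mol⁻¹ and the ash run 0.268 L mol⁻¹, although their partner differs fourfold. We therefore carry the mean, 0.278 L mol⁻¹, as the odds per molar, a selectivity factor. The alder run, with about twice the charge, reads 0.206 L mol⁻¹, lower than that, so we let the inverse of the odds run linearly with the charge.

Two extremes bracket the flasks. If the portions follow as in maple and ash, a molecule meets their loading, and the share of target is 23.1%. If each portion were gone before the next, the loading would be a third of the charge, the odds per molar 0.357 L mol⁻¹, and the share 27.8%.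

Summer has the interval of maple and ash, so we place summer at the first extreme. Maple's substrate just after its dosing reads a lifetime of 9.94 h, which we borrow for the dosing stretch although maple has less coupling partner. The peak loading then comes to 82.9% of the charge on maple's interval and 54.9% on autumn's, which puts autumn 56.5% of the way to the second extreme. Autumn's mean portion also goes in 6.00 h later than summer's, and maple's closing lifetime of 31.7 h turns maple's final 4.7% of unused substrate into 5.68% for autumn. Taking these off, we reckon 22.0% for summer and 24.3% for autumn, with winter between. That is a rise of 2.3 percentage points, so we commit to "hardly changes".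

The forecast gives 20.5%, 22.5%, 25%, rises all the way, on the ground that “Slower dosing keeps free substrate lower and later”.

The flasks give 22.1%, 22.6% and 23.0%: hardly changes. At the end, free substrate stands at 3.98% in summer and 5.50% in autumn.

    substrate + coupling partner → target (k = 0.0230 L mol⁻¹ h⁻¹)
    substrate → side product A (k = 0.0310 h⁻¹)
    2 substrate → side product B (k = 0.0410 L mol⁻¹ h⁻¹)
    substrate + target ⇌ idle adduct, settled at all times (K = 41.0 L mol⁻¹)

Carried over to these end values, the odds per molar come to 0.277 L mol⁻¹ in summer and 0.298 L mol⁻¹ in autumn.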